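All four members are (1S,2R,5R,6S)-2,6-diaryl-3,7-dioxabicyclo[3.3.0]octan-1-ols; they differ only in a 5-methoxy group on either aryl ring and in acetylation of the bridgehead C1–OH. Shared intermediate 15 holds the complete core with the phenols benzylated, Br on the C2-aryl ring, Cl on the C6-aryl ring (each exchangeable for H or OMe) and the free C1–OH. The trunk cuts the C1–C2 bond: Norrish–Yang photocyclisation of a 4-(arylmethoxymethyl)-5-aryl-dihydrofuran-3(2H)-one. It exploits the fact that the carbinol carbon C1 and the benzylic C2–H sit 1,5 to each other across O3 (C1–C5–C4–O3–C2); 1,6-hydrogen transfer to the ketone and biradical recombination close the C1–C2–O3–C4–C5 ring and set the tertiary carbinol C1 and C2 in one operation. Only C6 is set by catalysis; C5 follows by trans-alkylation, C1 and C2 in the photoreaction.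

Key step: step 8
Shared intermediate: compound 15

Remark: core locants follow 3,7-dioxabicyclo[3.3.0]octane (C1 = carbinol bridgehead, C2 = ArCH next to it, O3, C4, C5 = CH bridgehead, C6 = other ArCH, O7, C8); 5-chlorovanillin, 5-bromovanillin, allenylboronic acid pinacol ester and chloromethyl methyl sulfide are taken as commercial.

**Trunk**

Step 1
Reactants: 1 5-chlorovanillin
Product: 2 4-(benzyloxy)-3-chloro-5-methoxybenzaldehyde
Conditions: BnBr, K2CO3, DMF, 60 °C
Reagents that add atoms: benzyl bromide, BrCc1ccccc1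
Why: Williamson ether synthesis on the only acidic OH; the benzyl ether prevents quinone-methide chemistry at the later benzylic ether carbon and is removed at the end together with the halogen handle.

Step 2
Reactants: 2 4-(benzyloxy)-3-chloro-5-methoxybenzaldehyde; 3 allenylboronic acid pinacol ester
Product: 5 (S)-1-[4-(benzyloxy)-3-chloro-5-methoxyphenyl]but-3-yn-1-ol, via O-pinacolboryl ether 4 (not isolated)
Conditions: (S)-TRIP (5 mol %), 4 Å MS, PhMe, −20 °C; aq. NaHCO3 work-up
Reagents that add atoms: none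
Why: Chiral phosphoric acid-catalysed allenylboration (SE2' propargylation) through a closed six-membered transition state in which the acid binds the boronate oxygen and the formyl H; the catalyst antipode is chosen so that the aldehyde face leading to the (S)-carbinol (C6 of the core) is attacked, the only stereocentre set by a chiral reagent.

Step 3
Reactants: 5 (S)-1-[4-(benzyloxy)-3-chloro-5-methoxyphenyl]but-3-yn-1-ol
Product: 6 (S)-5-[4-(benzyloxy)-3-chloro-5-methoxyphenyl]dihydrofuran-3(2H)-one
Conditions: BrettPhosAuNTf2 (5 mol %), 2,6-dibromopyridine N-oxide (1.5 equiv), DCE, rt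
Reagents that add atoms: 2,6-dibromopyridine N-oxide, [O-][n+]1c(Br)cccc1Br
Why: Gold-catalysed alkyne oxidation, in which the N-oxide adds to the internal carbon of the Au-bound terminal alkyne, N–O cleavage gives an α-oxo gold carbene and intramolecular O–H insertion closes the five-membered ketone without touching the carbinol centre; this oxidant needs no acid additive, so the electron-rich benzylic alcohol should not ionise.

Step 4
Reactants: 7 5-bromovanillin
Product: 8 4-(benzyloxy)-3-bromo-5-methoxybenzaldehyde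
Conditions: BnBr, K2CO3, DMF, 60 °C
Reagents that add atoms: benzyl bromide, BrCc1ccccc1
Why: Williamson ether synthesis on the phenol, as in step 1.

Step 5
Reactants: 8 4-(benzyloxy)-3-bromo-5-methoxybenzaldehyde
Product: 9 [4-(benzyloxy)-3-bromo-5-methoxyphenyl]methanol
Conditions: NaBH4, MeOH/THF, 0 °C
Reagents that add atoms: none
Why: Borohydride reduction of the aldehyde; the aryl bromide and benzyl ether are inert.

Step 6
Reactants: 9 [4-(benzyloxy)-3-bromo-5-methoxyphenyl]methanol; 10 chloromethyl methyl sulfide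
Product: 11 2-(benzyloxy)-1-bromo-3-methoxy-5-{[(methylsulfanyl)methoxy]methyl}benzene
Conditions: NaH, NaI (cat.), DME, 0 °C to rt
Reagents that add atoms: none
Why: Williamson formation of a methylthiomethyl (MTM) ether from the alkoxide; the MTM ether is a storable precursor of the chloromethyl ether, which for an electron-rich benzyl alcohol cannot be made with HCl/formaldehyde without benzylic chloride formation.

Step 7
Reactants: 6 (S)-5-[4-(benzyloxy)-3-chloro-5-methoxyphenyl]dihydrofuran-3(2H)-one; 11 2-(benzyloxy)-1-bromo-3-methoxy-5-{[(methylsulfanyl)methoxy]methyl}benzene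
Product: 14 (4R,5S)-5-[4-(benzyloxy)-3-chloro-5-methoxyphenyl]-4-({[4-(benzyloxy)-3-bromo-5-methoxyphenyl]methoxy}methyl)dihydrofuran-3(2H)-one, via 2-(benzyloxy)-1-bromo-5-[(chloromethoxy)methyl]-3-methoxybenzene 12 (not isolated), via lithium (5S)-5-[4-(benzyloxy)-3-chloro-5-methoxyphenyl]-2,5-dihydrofuran-3-olate 13 (not isolated)
Conditions: 11, SO2Cl2, CH2Cl2, −78 °C, then evaporate; 6, LDA, THF, −78 °C; add 12, −78 to −40 °C; AcOH quench
Reagents that add atoms: none
Why: Kinetic LDA deprotonation of a 3-oxotetrahydrofuran should occur at C4, away from the oxygen-bearing C2 (lone-pair repulsion disfavours the C2 enolate), and SN2 enolate alkylation by the reactive chloromethyl ether takes place anti to the C5 aryl group, giving the trans-4,5 isomer, which is also the thermodynamic one (this sets C5 of the core).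

Step 8
Reactants: 14 (4R,5S)-5-[4-(benzyloxy)-3-chloro-5-methoxyphenyl]-4-({[4-(benzyloxy)-3-bromo-5-methoxyphenyl]methoxy}methyl)dihydrofuran-3(2H)-one
Product: 15 (1S,2R,5R,6S)-2-[4-(benzyloxy)-3-bromo-5-methoxyphenyl]-6-[4-(benzyloxy)-3-chloro-5-methoxyphenyl]-3,7-dioxabicyclo[3.3.0]octan-1-ol
Conditions: hν (medium-pressure Hg, Pyrex, λ > 300 nm), degassed PhH (0.01 M), rt
Reagents that add atoms: none
Why: n→π* excitation of the ketone is followed by 1,6-hydrogen transfer from the benzylic ether C–H (future C2) through a seven-membered transition state, and the resulting 1,5-biradical (C1 ketyl/C2 α-oxy benzyl radical) recombines; this is a Norrish–Yang photocyclisation of a β-alkoxy ketone to a tetrahydrofuran-3-ol. The C1–C2–O3–C4–C5 ring closes by radical–radical coupling to a five-membered ring, and the benzylic ether hydrogens are the only ones within reach of the carbonyl oxygen. C1 is set by the tether: the CH2–O–CH arm on C5 can reach only its own face of the ketone, which gives the cis-fused bicycle with OH cis to H-5. C2 is set in the ring closure by the aryl group turning to the convex face, away from the C8 methylene of the existing ring and cis to the small OH. The step needs hydrogen transfer to outrun Norrish type I cleavage and excitation of the haloarenes; the doubly activated (benzylic, α-oxy) C–H and irradiation above 300 nm, where essentially only the ketone absorbs, should secure this.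

**Branches**

Branch to 8-hydroxypinoresinol (compound 16)

Step 9
Reactants: 15 (1S,2R,5R,6S)-2-[4-(benzyloxy)-3-bromo-5-methoxyphenyl]-6-[4-(benzyloxy)-3-chloro-5-methoxyphenyl]-3,7-dioxabicyclo[3.3.0]octan-1-ol
Product: 16 8-hydroxypinoresinol
Conditions: H2 (1 atm), 10% Pd/C, NaOAc, EtOAc/MeOH, rt
Reagents that add atoms: none
Why: Pd-catalysed hydrogenolysis cleaves the two primary aryl benzyl ethers (phenoxide leaving group) and, with acetate as HX scavenger, the Ar–Br and Ar–Cl bonds, whereas the two secondary benzylic C–O bonds of the bicycle (dialkyl ethers, alkoxide leaving group, hindered) should react far more slowly in the non-acidic buffered medium and are spared by stopping at full debenzylation.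

Branch to 1-Acetoxypinoresinol (compound 18)

Step 10
Reactants: 15 (1S,2R,5R,6S)-2-[4-(benzyloxy)-3-bromo-5-methoxyphenyl]-6-[4-(benzyloxy)-3-chloro-5-methoxyphenyl]-3,7-dioxabicyclo[3.3.0]octan-1-ol
Product: 17 (1S,2R,5R,6S)-2-[4-(benzyloxy)-3-bromo-5-methoxyphenyl]-6-[4-(benzyloxy)-3-chloro-5-methoxyphenyl]-3,7-dioxabicyclo[3.3.0]octan-1-yl acetate
Conditions: Ac2O, DMAP, Et3N, CH2Cl2, 40 °C
Reagents that add atoms: acetic anhydride, CC(=O)OC(C)=O
Why: DMAP-catalysed acylation (N-acetylpyridinium) of the tertiary alcohol, which is the only free hydroxyl group at this stage because both phenols are benzylated, so no site selection is needed.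

Step 11
Reactants: 17 (1S,2R,5R,6S)-2-[4-(benzyloxy)-3-bromo-5-methoxyphenyl]-6-[4-(benzyloxy)-3-chloro-5-methoxyphenyl]-3,7-dioxabicyclo[3.3.0]octan-1-yl acetate
Product: 18 1-Acetoxypinoresinol
Conditions: H2 (1 atm), 10% Pd/C, NaOAc, EtOAc/EtOH, rt
Reagents that add atoms: none
Why: Hydrogenolysis of the aryl benzyl ethers and hydrodehalogenation as in step 9; the tertiary acetate is inert to neutral hydrogenation and the ring benzylic ethers are spared for the reasons given there.

Branch to Fraxiresinol (compound 20)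

Step 12
Reactants: 15 (1S,2R,5R,6S)-2-[4-(benzyloxy)-3-bromo-5-methoxyphenyl]-6-[4-(benzyloxy)-3-chloro-5-methoxyphenyl]-3,7-dioxabicyclo[3.3.0]octan-1-ol
Product: 19 (1S,2R,5R,6S)-2-[4-(benzyloxy)-3,5-dimethoxyphenyl]-6-[4-(benzyloxy)-3-chloro-5-methoxyphenyl]-3,7-dioxabicyclo[3.3.0]octan-1-ol
Conditions: CuI (10 mol %), 3,4,7,8-tetramethyl-1,10-phenanthroline (20 mol %), Cs2CO3, MeOH/PhMe, 110 °C (sealed tube)
Reagents that add atoms: methanol, CO
Why: Ullmann-type Cu-catalysed C–O coupling, in which the Ar–Br bond on the C2-aryl ring is activated by the phenanthroline–Cu(I) methoxide far faster than the electron-rich, unactivated Ar–Cl bond on the C6-aryl ring, so only the ring next to the carbinol is methoxylated; the benzylated phenols exclude base-induced quinone-methide epimerisation.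

Step 13
Reactants: 19 (1S,2R,5R,6S)-2-[4-(benzyloxy)-3,5-dimethoxyphenyl]-6-[4-(benzyloxy)-3-chloro-5-methoxyphenyl]-3,7-dioxabicyclo[3.3.0]octan-1-ol
Product: 20 Fraxiresinol
Conditions: H2 (1 atm), 10% Pd/C, NaOAc, EtOAc/MeOH, rt
Reagents that add atoms: none
Why: Hydrogenolysis of both aryl benzyl ethers and hydrodechlorination of the now unneeded C–Cl handle, with the same selectivity over the ring benzylic ethers as in step 9.

Branch to 8-Hydroxysyringaresinol (compound 22)

Step 14
Reactants: 15 (1S,2R,5R,6S)-2-[4-(benzyloxy)-3-bromo-5-methoxyphenyl]-6-[4-(benzyloxy)-3-chloro-5-methoxyphenyl]-3,7-dioxabicyclo[3.3.0]octan-1-ol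
Product: 21 (1S,2R,5R,6S)-2,6-bis[4-(benzyloxy)-3,5-dimethoxyphenyl]-3,7-dioxabicyclo[3.3.0]octan-1-ol
Conditions: tBuBrettPhos Pd G3 (5 mol %), NaOtBu, MeOH (excess), 1,4-dioxane, 60 °C
Reagents that add atoms: methanol, CO
Why: Pd-catalysed C–O cross-coupling with a bulky biarylphosphine, which undergoes oxidative addition into both Ar–Br and Ar–Cl and favours C–O reductive elimination over β-hydride elimination, so both halogen handles become OMe; the hindered tertiary alkoxide does not compete with the excess of methoxide.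

Step 15
Reactants: 21 (1S,2R,5R,6S)-2,6-bis[4-(benzyloxy)-3,5-dimethoxyphenyl]-3,7-dioxabicyclo[3.3.0]octan-1-ol
Product: 22 8-Hydroxysyringaresinol
Conditions: H2 (1 atm), 10% Pd/C, EtOAc/MeOH, rt
Reagents that add atoms: none
Why: Hydrogenolysis of the two primary aryl benzyl ethers, which are cleaved much faster than the secondary ring benzylic ethers under neutral conditions.

**Compound list**

1 | 5-chlorovanillin (3-chloro-4-hydroxy-5-methoxybenzaldehyde) | COc1cc(C=O)cc(Cl)c1O | starting material
2 | 4-(benzyloxy)-3-chloro-5-methoxybenzaldehyde | COc1cc(C=O)cc(Cl)c1OCc1ccccc1 | intermediate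
3 | allenylboronic acid pinacol ester | C=C=CB1OC(C)(C)C(C)(C)O1 | starting material
4 | 2-{[(1S)-1-[4-(benzyloxy)-3-chloro-5-methoxyphenyl]but-3-yn-1-yl]oxy}-4,4,5,5-tetramethyl-1,3,2-dioxaborolane | COc1cc([C@H](CC#C)OB2OC(C)(C)C(C)(C)O2)cc(Cl)c1OCc1ccccc1 | intermediate
5 | (S)-1-[4-(benzyloxy)-3-chloro-5-methoxyphenyl]but-3-yn-1-ol | COc1cc([C@H](CC#C)O)cc(Cl)c1OCc1ccccc1 | intermediate
6 | (S)-5-[4-(benzyloxy)-3-chloro-5-methoxyphenyl]dihydrofuran-3(2H)-one | COc1cc([C@H]2OCC(=O)C2)cc(Cl)c1OCc1ccccc1 | intermediate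
7 | 5-bromovanillin (3-bromo-4-hydroxy-5-methoxybenzaldehyde) | COc1cc(C=O)cc(Br)c1O | starting material
8 | 4-(benzyloxy)-3-bromo-5-methoxybenzaldehyde | COc1cc(C=O)cc(Br)c1OCc1ccccc1 | intermediate
9 | [4-(benzyloxy)-3-bromo-5-methoxyphenyl]methanol | COc1cc(CO)cc(Br)c1OCc1ccccc1 | intermediate
10 | chloromethyl methyl sulfide | CSCCl | starting material
11 | 2-(benzyloxy)-1-bromo-3-methoxy-5-{[(methylsulfanyl)methoxy]methyl}benzene | COc1cc(COCSC)cc(Br)c1OCc1ccccc1 | intermediate
12 | 2-(benzyloxy)-1-bromo-5-[(chloromethoxy)methyl]-3-methoxybenzene | COc1cc(COCCl)cc(Br)c1OCc1ccccc1 | intermediate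
13 | lithium (5S)-5-[4-(benzyloxy)-3-chloro-5-methoxyphenyl]-2,5-dihydrofuran-3-olate | COc1cc([C@H]2OCC(O[Li])=C2)cc(Cl)c1OCc1ccccc1 | intermediate
14 | (4R,5S)-5-[4-(benzyloxy)-3-chloro-5-methoxyphenyl]-4-({[4-(benzyloxy)-3-bromo-5-methoxyphenyl]methoxy}methyl)dihydrofuran-3(2H)-one | COc1cc([C@H]2OCC(=O)[C@@H]2COCc2cc(Br)c(OCc3ccccc3)c(OC)c2)cc(Cl)c1OCc1ccccc1 | intermediate
15 | (1S,2R,5R,6S)-2-[4-(benzyloxy)-3-bromo-5-methoxyphenyl]-6-[4-(benzyloxy)-3-chloro-5-methoxyphenyl]-3,7-dioxabicyclo[3.3.0]octan-1-ol | COc1cc([C@H]2OC[C@]3(O)[C@@H](c4cc(Br)c(OCc5ccccc5)c(OC)c4)OC[C@H]23)cc(Cl)c1OCc1ccccc1 | intermediate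
16 | 8-hydroxypinoresinol | COc1cc([C@H]2OC[C@]3(O)[C@@H](c4ccc(O)c(OC)c4)OC[C@H]23)ccc1O | target
17 | (1S,2R,5R,6S)-2-[4-(benzyloxy)-3-bromo-5-methoxyphenyl]-6-[4-(benzyloxy)-3-chloro-5-methoxyphenyl]-3,7-dioxabicyclo[3.3.0]octan-1-yl acetate | COc1cc([C@H]2OC[C@]3(OC(C)=O)[C@@H](c4cc(Br)c(OCc5ccccc5)c(OC)c4)OC[C@H]23)cc(Cl)c1OCc1ccccc1 | intermediate
18 | 1-Acetoxypinoresinol | COc1cc([C@H]2OC[C@]3(OC(C)=O)[C@@H](c4ccc(O)c(OC)c4)OC[C@H]23)ccc1O | target
19 | (1S,2R,5R,6S)-2-[4-(benzyloxy)-3,5-dimethoxyphenyl]-6-[4-(benzyloxy)-3-chloro-5-methoxyphenyl]-3,7-dioxabicyclo[3.3.0]octan-1-ol | COc1cc([C@H]2OC[C@]3(O)[C@@H](c4cc(OC)c(OCc5ccccc5)c(OC)c4)OC[C@H]23)cc(Cl)c1OCc1ccccc1 | intermediate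
20 | Fraxiresinol | COc1cc([C@H]2OC[C@]3(O)[C@@H](c4cc(OC)c(O)c(OC)c4)OC[C@H]23)ccc1O | target
21 | (1S,2R,5R,6S)-2,6-bis[4-(benzyloxy)-3,5-dimethoxyphenyl]-3,7-dioxabicyclo[3.3.0]octan-1-ol | COc1cc([C@H]2OC[C@]3(O)[C@@H](c4cc(OC)c(OCc5ccccc5)c(OC)c4)OC[C@H]23)cc(OC)c1OCc1ccccc1 | intermediate
22 | 8-Hydroxysyringaresinol | COc1cc([C@H]2OC[C@]3(O)[C@@H](c4cc(OC)c(O)c(OC)c4)OC[C@H]23)cc(OC)c1O | target

Totals for Fraxiresinol (compound 20): total step count 10, longest linear sequence 7
Totals for 8-hydroxypinoresinol (compound 16): total step count 9, longest linear sequence 6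
Totals for 8-Hydroxysyringaresinol (compound 22): total step count 10, longest linear sequence 7
Totals for 1-Acetoxypinoresinol (compound 18): total step count 10, longest linear sequence 7

**Steps most likely to fail**

Step 8. Photolysis of the aryl C–Br bond (direct, or by energy transfer from the excited ketone) and Norrish type I cleavage of the α-alkoxy ketone may compete with the 1,6-hydrogen transfer. The fallback carries no bromine through the photoreaction and installs it afterwards by phenol-directed bromination; it sets out from compound 6 and returns at compound 15. Commercial [4-(benzyloxy)-3-methoxyphenyl]methanol is converted as in step 6 into its methylthiomethyl ether F1 and with SO2Cl2 into the chloromethyl ether F2, which alkylates the lithium enolate 13 of ketone 6 as in step 7 to give the bromine-free ketone F3. Photocyclisation as in step 8 should give the bicyclic alcohol F4. Hydrogenolysis over Pd/C without base (EtOAc, rt) removes both benzyl groups while the aryl chloride is retained, giving the chloro-diphenol F5. NBS (1 equiv, cat. i-Pr2NH, CH2Cl2, 0 °C) then brominates the only free position ortho to a phenolic OH, C5 of the C2-aryl ring (on the other ring both ortho positions carry Cl and OMe), giving the bromo-chloro-diphenol F6. Benzylation (BnBr, K2CO3, DMF) returns compound 15.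

Step 7. Proton exchange between product and unreacted enolate, followed by β-elimination of the arylmethoxide or a second alkylation, and partial enolisation towards C2 may erode the alkylation. The fallback replaces the basic enolate alkylation by a Lewis-acid Mukaiyama-type alkylation; it sets out from compound 6 and returns at compound 14. Ketone 6 is converted (LDA, TMSCl, THF, −78 °C) into the silyl enol ether F7, which is isolated and whose regiochemistry is checked. F7 is treated with chloromethyl ether 12 and catalytic ZnBr2 (CH2Cl2, −20 °C) so that C–C bond formation goes through the oxocarbenium ion in a non-basic medium, giving 14.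

Step 14. Incomplete oxidative addition into the electron-rich, ortho-alkoxy aryl chloride and reduction by β-hydride elimination from Pd–OMe may leave mono-methoxylated or dehalogenated material. The fallback makes both coupling sites bromides by phenol-directed bromination; it sets out from compound 16 and returns at compound 21. 8-hydroxypinoresinol 16 is brominated ortho to both phenolic OH groups (NBS, 2 equiv, cat. i-Pr2NH, CH2Cl2, 0 °C) to give the dibromide F8. Benzylation (BnBr, K2CO3, DMF) gives the dibenzyl ether F9. Double Cu-catalysed methoxylation under the conditions of step 12 then gives 21.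

**Further compounds**

F1 | step 8 | 1-(benzyloxy)-2-methoxy-4-{[(methylsulfanyl)methoxy]methyl}benzene | COc1cc(COCSC)ccc1OCc1ccccc1
F2 | step 8 | 1-(benzyloxy)-4-[(chloromethoxy)methyl]-2-methoxybenzene | COc1cc(COCCl)ccc1OCc1ccccc1
F3 | step 8 | (4R,5S)-5-[4-(benzyloxy)-3-chloro-5-methoxyphenyl]-4-({[4-(benzyloxy)-3-methoxyphenyl]methoxy}methyl)dihydrofuran-3(2H)-one | COc1cc([C@H]2OCC(=O)[C@@H]2COCc2ccc(OCc3ccccc3)c(OC)c2)cc(Cl)c1OCc1ccccc1
F4 | step 8 | (1S,2R,5R,6S)-2-[4-(benzyloxy)-3-methoxyphenyl]-6-[4-(benzyloxy)-3-chloro-5-methoxyphenyl]-3,7-dioxabicyclo[3.3.0]octan-1-ol | COc1cc([C@H]2OC[C@]3(O)[C@@H](c4ccc(OCc5ccccc5)c(OC)c4)OC[C@H]23)cc(Cl)c1OCc1ccccc1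
F5 | step 8 | (1S,2R,5R,6S)-6-(3-chloro-4-hydroxy-5-methoxyphenyl)-2-(4-hydroxy-3-methoxyphenyl)-3,7-dioxabicyclo[3.3.0]octan-1-ol | COc1cc([C@H]2OC[C@]3(O)[C@@H](c4ccc(O)c(OC)c4)OC[C@H]23)cc(Cl)c1O
F6 | step 8 | (1S,2R,5R,6S)-2-(3-bromo-4-hydroxy-5-methoxyphenyl)-6-(3-chloro-4-hydroxy-5-methoxyphenyl)-3,7-dioxabicyclo[3.3.0]octan-1-ol | COc1cc([C@H]2OC[C@]3(O)[C@@H](c4cc(Br)c(O)c(OC)c4)OC[C@H]23)cc(Cl)c1O
F7 | step 7 | {[(5S)-5-[4-(benzyloxy)-3-chloro-5-methoxyphenyl]-2,5-dihydrofuran-3-yl]oxy}trimethylsilane | COc1cc([C@H]2OCC(O[Si](C)(C)C)=C2)cc(Cl)c1OCc1ccccc1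
F8 | step 14 | (1S,2R,5R,6S)-2,6-bis(3-bromo-4-hydroxy-5-methoxyphenyl)-3,7-dioxabicyclo[3.3.0]octan-1-ol | COc1cc([C@H]2OC[C@]3(O)[C@@H](c4cc(Br)c(O)c(OC)c4)OC[C@H]23)cc(Br)c1O
F9 | step 14 | (1S,2R,5R,6S)-2,6-bis[4-(benzyloxy)-3-bromo-5-methoxyphenyl]-3,7-dioxabicyclo[3.3.0]octan-1-ol | COc1cc([C@H]2OC[C@]3(O)[C@@H](c4cc(Br)c(OCc5ccccc5)c(OC)c4)OC[C@H]23)cc(Br)c1OCc1ccccc1
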